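**Plan**

1. Retrosynthetic cuts, in order: C5–OOH with the C4=C15 shift (Schenck ene on a C4=C5 alkene); the C3–O acyl bond (angelate); C11–C12 and C11=C13 of the acrylate (alkyne hydroesterification, aldehyde homologation); C5–C6 of ring B (one-carbon ring expansion); C4=C5 and C1–C10 of ring A (aldol, Michael).
2. Forward order: the cyclopentane C5/C7/C8/C9/C10 comes first, ring A is annulated onto it, and ring B is then made by inserting C6 between C5 and C7 of that five-membered ring.
3. Enabling feature: C5 is at once a ring-B atom and the β-carbon of the ring-A enone (C3=O, C4=C5), and C7 carries a carboxyl-level carbon (C11). A C6 radical on C7 can therefore add to C5, and the C5–C7 bond can then break to an ester-stabilised C7 radical.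
4. Stereochemistry: C10 from an (R)-1-phenylethylamine imine in the Michael step; C7 from axial hydrogen transfer to the C7 radical (also the more stable epimer); C3 from axial hydride delivery (Luche); C5 from α-face singlet-oxygen attack anti to the C10 methyl; the Z ester from angelic acid.

Key step: step 6

Remark: eudesmane numbering (C1–C15) is used for all intermediates (in the cyclopentanes the ketone carbon is C5, the ester-bearing carbon C7, the methyl-bearing carbon C10); centres that are epimerisable or erased later (C7 in 3–11, C10 in 1–7) are left undefined in the SMILES.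

Step 1
Reactants: 1 2-methylcyclopentanone (racemic); 2 dimethyl carbonate
Product: 3 methyl 3-methyl-2-oxocyclopentane-1-carboxylate (mixture of stereoisomers)
Conditions: NaH (2.2 equiv), THF, reflux; then aq. HCl
Reagents that add atoms: none
Why: A crossed Claisen acylation places the ester on the unsubstituted α-carbon, because only that β-keto ester can be held as its enolate while acylation at the methyl-bearing carbon is reversible; no stereocentre of the target is set here.

Step 2
Reactants: 3 methyl 3-methyl-2-oxocyclopentane-1-carboxylate; 4 dibromomethane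
Product: 5 methyl 1-(bromomethyl)-3-methyl-2-oxocyclopentane-1-carboxylate (mixture of stereoisomers)
Conditions: NaH, THF–DMPU, 0 °C; CH2Br2 (5 equiv), 60 °C
Reagents that add atoms: none
Why: C-Alkylation of the β-keto ester enolate with excess dibromomethane is the standard way to an α-(bromomethyl) β-keto ester; the new quaternary carbon (future C7) forms as both epimers, which converge when it becomes a radical in step 6.

Step 3
Reactants: 5 methyl 1-(bromomethyl)-3-methyl-2-oxocyclopentane-1-carboxylate; 6 (R)-1-phenylethylamine
Product: 7 methyl 1-(bromomethyl)-3-methyl-2-{[(1R)-1-phenylethyl]imino}cyclopentane-1-carboxylate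
Conditions: TiCl4 (0.55 equiv), Et3N (3 equiv), toluene, 0 °C to rt
Reagents that add atoms: none
Why: TiCl4-mediated ketimine condensation tolerates a ketone flanked by a quaternary carbon, and because that carbon has no hydrogen the imine can tautomerise to the secondary enamine only towards the methyl-bearing carbon (future C10).

Step 4
Reactants: 7 methyl 1-(bromomethyl)-3-methyl-2-{[(1R)-1-phenylethyl]imino}cyclopentane-1-carboxylate; 8 pent-1-en-3-one (ethyl vinyl ketone)
Product: 10 methyl (3S)-1-(bromomethyl)-3-methyl-2-oxo-3-(3-oxopentyl)cyclopentane-1-carboxylate (both C1 epimers), via Michael adduct imine 9 (not isolated)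
Conditions: THF, 40 °C; then 20% aq. AcOH, rt
Reagents that add atoms: water, O
Why: In this auxiliary-controlled Michael addition of a chiral secondary enamine (compact aza-ene-like transition state with NH transfer) the enone is taken up on the enamine face remote from the phenyl group of the (R)-auxiliary, which should set the quaternary C10 as S (the mirror image of the established sense for (S)-amine imines of 2-methylcycloalkanones), and mild acid then hydrolyses the imine.

Step 5
Reactants: 10 methyl (3S)-1-(bromomethyl)-3-methyl-2-oxo-3-(3-oxopentyl)cyclopentane-1-carboxylate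
Product: 11 methyl (3aS)-1-(bromomethyl)-3a,7-dimethyl-6-oxo-2,3,3a,4,5,6-hexahydro-1H-indene-1-carboxylate (both C1 epimers)
Conditions: TsOH·H2O (cat.), toluene, reflux, Dean–Stark
Reagents that add atoms: none
Why: Acid-catalysed aldol condensation (the closing stage of a Robinson annulation) forms ring A at the cyclopentanone carbonyl, and acid is used because alkoxide would open the non-enolisable β-keto ester by retro-Claisen cleavage; no stereocentre is formed.

Step 6
Reactants: 11 methyl (3aS)-1-(bromomethyl)-3a,7-dimethyl-6-oxo-2,3,3a,4,5,6-hexahydro-1H-indene-1-carboxylate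
Product: 12 methyl (2R,4aS)-4a,8-dimethyl-7-oxo-1,2,3,4,4a,5,6,7-octahydronaphthalene-2-carboxylate
Conditions: (Me3Si)3SiH (1.3 equiv), AIBN (0.2 equiv), benzene, 80 °C, syringe-pump addition, 0.01 M
Reagents that add atoms: none
Why: Proposed new method: silyl-radical abstraction of bromine gives the primary radical C6 on the quaternary C7, which adds 3-exo-trig to C5, the β-carbon of the ring-A enone, to give a cyclopropylcarbinyl radical at C4 that is stabilised by the C3 carbonyl; β-scission of the strained C5–C7 bond then restores the C4=C5 enone and leaves the ester-stabilised radical at C7, which takes hydrogen from the silane. The closest known reaction types are the Dowd–Beckwith one-carbon ring expansion of α-halomethyl β-keto esters (acceptor C=O) and the homoallyl–cyclopropylcarbinyl (1,2-vinyl shift) radical rearrangement; an enone β-carbon as the acceptor is the untested element. The only closure is the transient cyclopropane C5–C6–C7 (3-exo-trig); ring B (C5, C6, C7, C8, C9, C10) arises from the cyclopentane (C5, C7, C8, C9, C10) by insertion of C6, that is by ring expansion and not by cyclisation. The one new stereocentre, C7, is set in the hydrogen transfer: the planar ester-conjugated radical is approached along the axial α-direction, which is open because C5 is sp2 and only H9α flanks it, so that the ester ends equatorial (7β), which is also the more stable epimer. The step needs rearrangement to outrun direct reduction of the C6 radical and a 1,5-hydrogen shift from the C15 methyl; the fully substituted C7, the polarity match between the alkyl radical and the enone β-carbon, the gain of an α-ester radical with release of cyclopentane and allylic strain, and slow addition of a sluggish hydrogen donor at high dilution should secure it. C10 is not touched.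

Step 7
Reactants: 12 methyl (2R,4aS)-4a,8-dimethyl-7-oxo-1,2,3,4,4a,5,6,7-octahydronaphthalene-2-carboxylate
Product: 13 (2R,4aS)-4a,8-dimethyl-7-oxo-1,2,3,4,4a,5,6,7-octahydronaphthalene-2-carboxylic acid
Conditions: LiOH·H2O, THF–H2O, 0 °C to rt; then 1 M HCl
Reagents that add atoms: lithium hydroxide, [Li+].[OH-]
Why: Saponification of the secondary methyl ester with LiOH leaves the tetrasubstituted enone alone and does not disturb C7, since the carboxylate is not enolised under these conditions.

Step 8
Reactants: 13 (2R,4aS)-4a,8-dimethyl-7-oxo-1,2,3,4,4a,5,6,7-octahydronaphthalene-2-carboxylic acid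
Product: 15 (2R,4aS)-4a,8-dimethyl-7-oxo-1,2,3,4,4a,5,6,7-octahydronaphthalene-2-carbaldehyde, via acid chloride 14 (not isolated)
Conditions: (COCl)2, DMF (cat.), CH2Cl2, 0 °C; evaporate; LiAlH(Ot-Bu)3 (1.05 equiv), THF, −78 °C
Reagents that add atoms: oxalyl chloride, O=C(Cl)C(Cl)=O (chlorine of 14 only; 15 gains only hydrogen)
Why: Conversion to the acid chloride and partial reduction with the hindered hydride LiAlH(Ot-Bu)3 at −78 °C is the classical acid-to-aldehyde sequence, and at this temperature the reagent should not attack the hindered, conjugated ketone.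

Step 9
Reactants: 15 (2R,4aS)-4a,8-dimethyl-7-oxo-1,2,3,4,4a,5,6,7-octahydronaphthalene-2-carbaldehyde; 16 dimethyl (1-diazo-2-oxopropyl)phosphonate
Product: 17 (4aS,7R)-7-ethynyl-1,4a-dimethyl-4,4a,5,6,7,8-hexahydronaphthalen-2(3H)-one
Conditions: K2CO3, MeOH, 0 °C to rt
Reagents that add atoms: none
Why: Seyferth–Gilbert homologation with the Ohira–Bestmann reagent turns the aldehyde into the terminal alkyne (new carbon = C13) under carbonate in methanol, and if the aldehyde epimerises at C7 it drifts towards the equatorial 7β isomer that is wanted.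

Step 10
Reactants: 17 (4aS,7R)-7-ethynyl-1,4a-dimethyl-4,4a,5,6,7,8-hexahydronaphthalen-2(3H)-one
Product: 18 methyl 2-[(2R,4aS)-4a,8-dimethyl-7-oxo-1,2,3,4,4a,5,6,7-octahydronaphthalen-2-yl]prop-2-enoate (methyl 3-oxoeudesma-4,11(13)-dien-12-oate)
Conditions: Pd(OAc)2 (1 mol%), 2-pyridyldiphenylphosphine, MsOH (cat.), CO (30 bar), MeOH, 50 °C
Reagents that add atoms: carbon monoxide, [C-]#[O+]; methanol, CO
Why: Palladium hydride-catalysed hydromethoxycarbonylation of a terminal alkyne with a 2-pyridylphosphine ligand is Markovnikov-selective and gives the 2-substituted acrylate (C12 from CO) in one step without touching the enone or creating a stereocentre.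

Step 11
Reactants: 18 methyl 3-oxoeudesma-4,11(13)-dien-12-oate
Product: 19 methyl 2-[(2R,4aS,7S)-7-hydroxy-4a,8-dimethyl-1,2,3,4,4a,5,6,7-octahydronaphthalen-2-yl]prop-2-enoate (methyl 3β-hydroxyeudesma-4,11(13)-dien-12-oate)
Conditions: NaBH4, CeCl3·7H2O, MeOH, −78 °C
Reagents that add atoms: none
Why: Luche reduction gives 1,2-reduction of the enone only, with hydride entering axially on the α-face (anti to the axial C10 methyl) so that the equatorial 3β-alcohol (3S) results, while the acrylate is not reduced at −78 °C.

Step 12
Reactants: 19 methyl 3β-hydroxyeudesma-4,11(13)-dien-12-oate; 20 angelic acid [(2Z)-2-methylbut-2-enoic acid]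
Product: 21 (2S,4aS,7R)-7-(3-methoxy-3-oxoprop-1-en-2-yl)-1,4a-dimethyl-2,3,4,4a,5,6,7,8-octahydronaphthalen-2-yl (2Z)-2-methylbut-2-enoate (methyl 3β-angeloyloxyeudesma-4,11(13)-dien-12-oate)
Conditions: 20, 2,4,6-trichlorobenzoyl chloride, Et3N, toluene, rt; then 19, 80 °C (no DMAP)
Reagents that add atoms: none
Why: Yamaguchi-type esterification through the mixed anhydride, run without a nucleophilic catalyst, acylates the allylic alcohol with retention at C3 and avoids the Z-to-E (angelate to tiglate) isomerisation that DMAP or strong base would cause.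

Step 13
Reactants: 21 methyl 3β-angeloyloxyeudesma-4,11(13)-dien-12-oate
Product: 22 methyl 2-[(2R,4aS,7S,8aS)-8a-hydroperoxy-4a-methyl-8-methylidene-7-{[(2Z)-2-methylbut-2-enoyl]oxy}decahydronaphthalen-2-yl]prop-2-enoate (methyl 3β-angeloyloxy-5α-hydroperoxyeudesma-4(15),11(13)-dien-12-oate, the target)
Conditions: O2, tetraphenylporphyrin (cat.), visible light, CH2Cl2, −20 °C
Reagents that add atoms: dioxygen, O=O
Why: In this Schenck ene reaction singlet oxygen attacks the only electron-rich alkene (C4=C5), bonds to C5 on the α-face anti to the axial C10 methyl and abstracts a hydrogen of the C15 methyl (the group geminal to the bulky C3 carbon), which should give the 5α-hydroperoxide (5S) and the C4=C15 methylidene, whereas the acrylate and the angelate are too electron-poor to react.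

**Compound list**

1 | 2-methylcyclopentanone (racemic) | CC1CCCC1=O | starting material
2 | dimethyl carbonate | COC(=O)OC | starting material
3 | methyl 3-methyl-2-oxocyclopentane-1-carboxylate (mixture of stereoisomers) | COC(=O)C1CCC(C)C1=O | intermediate
4 | dibromomethane | BrCBr | starting material
5 | methyl 1-(bromomethyl)-3-methyl-2-oxocyclopentane-1-carboxylate (mixture of stereoisomers) | COC(=O)C1(CBr)CCC(C)C1=O | intermediate
6 | (R)-1-phenylethylamine | C[C@@H](N)c1ccccc1 | starting material
7 | methyl 1-(bromomethyl)-3-methyl-2-{[(1R)-1-phenylethyl]imino}cyclopentane-1-carboxylate (ring centres as mixture) | COC(=O)C1(CBr)CCC(C)C1=N[C@H](C)c1ccccc1 | intermediate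
8 | pent-1-en-3-one (ethyl vinyl ketone) | C=CC(=O)CC | starting material
9 | methyl (3S)-1-(bromomethyl)-3-methyl-3-(3-oxopentyl)-2-{[(1R)-1-phenylethyl]imino}cyclopentane-1-carboxylate (both C1 epimers) | CCC(=O)CC[C@]1(C)CCC(CBr)(C(=O)OC)C1=N[C@H](C)c1ccccc1 | intermediate
10 | methyl (3S)-1-(bromomethyl)-3-methyl-2-oxo-3-(3-oxopentyl)cyclopentane-1-carboxylate (both C1 epimers) | CCC(=O)CC[C@]1(C)CCC(CBr)(C(=O)OC)C1=O | intermediate
11 | methyl (3aS)-1-(bromomethyl)-3a,7-dimethyl-6-oxo-2,3,3a,4,5,6-hexahydro-1H-indene-1-carboxylate (both C1 epimers) | COC(=O)C1(CBr)CC[C@@]2(C)CCC(=O)C(C)=C21 | intermediate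
12 | methyl (2R,4aS)-4a,8-dimethyl-7-oxo-1,2,3,4,4a,5,6,7-octahydronaphthalene-2-carboxylate | COC(=O)[C@@H]1CC[C@@]2(C)CCC(=O)C(C)=C2C1 | intermediate
13 | (2R,4aS)-4a,8-dimethyl-7-oxo-1,2,3,4,4a,5,6,7-octahydronaphthalene-2-carboxylic acid | OC(=O)[C@@H]1CC[C@@]2(C)CCC(=O)C(C)=C2C1 | intermediate
14 | (2R,4aS)-4a,8-dimethyl-7-oxo-1,2,3,4,4a,5,6,7-octahydronaphthalene-2-carbonyl chloride | ClC(=O)[C@@H]1CC[C@@]2(C)CCC(=O)C(C)=C2C1 | intermediate
15 | (2R,4aS)-4a,8-dimethyl-7-oxo-1,2,3,4,4a,5,6,7-octahydronaphthalene-2-carbaldehyde | O=C[C@@H]1CC[C@@]2(C)CCC(=O)C(C)=C2C1 | intermediate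
16 | dimethyl (1-diazo-2-oxopropyl)phosphonate | COP(=O)(OC)C(=[N+]=[N-])C(C)=O | starting material
17 | (4aS,7R)-7-ethynyl-1,4a-dimethyl-4,4a,5,6,7,8-hexahydronaphthalen-2(3H)-one | C#C[C@@H]1CC[C@@]2(C)CCC(=O)C(C)=C2C1 | intermediate
18 | methyl 2-[(2R,4aS)-4a,8-dimethyl-7-oxo-1,2,3,4,4a,5,6,7-octahydronaphthalen-2-yl]prop-2-enoate | C=C(C(=O)OC)[C@@H]1CC[C@@]2(C)CCC(=O)C(C)=C2C1 | intermediate
19 | methyl 2-[(2R,4aS,7S)-7-hydroxy-4a,8-dimethyl-1,2,3,4,4a,5,6,7-octahydronaphthalen-2-yl]prop-2-enoate | C=C(C(=O)OC)[C@@H]1CC[C@@]2(C)CC[C@H](O)C(C)=C2C1 | intermediate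
20 | angelic acid, (2Z)-2-methylbut-2-enoic acid | C/C=C(/C)C(=O)O | starting material
21 | (2S,4aS,7R)-7-(3-methoxy-3-oxoprop-1-en-2-yl)-1,4a-dimethyl-2,3,4,4a,5,6,7,8-octahydronaphthalen-2-yl (2Z)-2-methylbut-2-enoate | C=C(C(=O)OC)[C@@H]1CC[C@@]2(C)CC[C@H](OC(=O)/C(C)=C\C)C(C)=C2C1 | intermediate
22 | methyl 2-[(2R,4aS,7S,8aS)-8a-hydroperoxy-4a-methyl-8-methylidene-7-{[(2Z)-2-methylbut-2-enoyl]oxy}decahydronaphthalen-2-yl]prop-2-enoate | C=C(C(=O)OC)[C@@H]1CC[C@@]2(C)CC[C@H](OC(=O)/C(C)=C\C)C(=C)[C@]2(OO)C1 | target

**Step count**

Total: 13 steps. Longest linear sequence: 13 steps (the route is linear; 2, 4, 6, 8, 16 and 20 are purchased reagents).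

**Steps most likely to fail**

Step 6 (proposed new method). The primary radical may be reduced before it rearranges, or be quenched by a 1,5-hydrogen shift from the C15 methyl, so that the five-membered ring survives. The fallback uses known chemistry and sets out from diketone 10, in which the cyclopentanone carbonyl (C5) is still present. A classical Dowd–Beckwith expansion with the ketone carbonyl as acceptor (Bu3SnH, AIBN, benzene, 80 °C, slow addition) should give methyl (1R,4S)-4-methyl-3-oxo-4-(3-oxopentyl)cyclohexane-1-carboxylate F1. NaOMe in MeOH then closes ring A by aldol condensation and equilibrates C7, and the route is rejoined at 12.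

Step 4. Carbon–carbon bond formation may be slow or poorly face-selective, because the enamine nitrogen is crowded by the quaternary neighbour and can hydrogen-bond to its ester; this would erode the configuration at C10. The fallback sets out from 5 and expands the ring before the quaternary centre is made. Dowd–Beckwith expansion (Bu3SnH, AIBN, benzene, 80 °C) gives methyl 4-methyl-3-oxocyclohexane-1-carboxylate F2, whose ketone is no longer flanked by a quaternary carbon. Condensation with 6 (TsOH cat., toluene, Dean–Stark) gives methyl 4-methyl-3-{[(1R)-1-phenylethyl]imino}cyclohexane-1-carboxylate F3. Addition to 8 (THF, rt) gives methyl (4S)-4-methyl-4-(3-oxopentyl)-3-{[(1R)-1-phenylethyl]imino}cyclohexane-1-carboxylate F4, and aqueous AcOH hydrolyses it to methyl (1R,4S)-4-methyl-3-oxo-4-(3-oxopentyl)cyclohexane-1-carboxylate F1 (C7 epimers). NaOMe in MeOH (aldol condensation, C7 equilibration) returns to the route at 12.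

Step 13. The ene reaction may lack regioselectivity: hydrogen abstraction from C6 (giving the 4α-hydroperoxide with a C5=C6 alkene) or from C3 can compete with abstraction from C15. The fallback sets out from 21. Epoxidation with m-CPBA (CH2Cl2, NaHCO3, 0 °C) on the α-face of the only electron-rich alkene gives the 4α,5α-epoxide of 21, methyl 3β-angeloyloxy-4α,5α-epoxyeudesm-11(13)-en-12-oate F5. Base-induced epoxide-to-allylic-alcohol isomerisation with diethylaluminium 2,2,6,6-tetramethylpiperidide (benzene, 0 °C; removal of a C15 proton) gives methyl 3β-angeloyloxy-5α-hydroxyeudesma-4(15),11(13)-dien-12-oate F6. Acid-catalysed perhydrolysis of this tertiary allylic alcohol (50% H2O2, cat. H2SO4, Et2O, 0 °C), through the allylic cation and attack at C5 anti to the C10 methyl, comes back to the route at 22.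

**Further compounds**

F1 | step 6 | methyl (1R,4S)-4-methyl-3-oxo-4-(3-oxopentyl)cyclohexane-1-carboxylate | CCC(=O)CC[C@]1(C)CC[C@@H](C(=O)OC)CC1=O
F2 | step 4 | methyl 4-methyl-3-oxocyclohexane-1-carboxylate (mixture of stereoisomers) | COC(=O)C1CCC(C)C(=O)C1
F3 | step 4 | methyl 4-methyl-3-{[(1R)-1-phenylethyl]imino}cyclohexane-1-carboxylate (ring centres as mixture) | COC(=O)C1CCC(C)C(=N[C@H](C)c2ccccc2)C1
F4 | step 4 | methyl (4S)-4-methyl-4-(3-oxopentyl)-3-{[(1R)-1-phenylethyl]imino}cyclohexane-1-carboxylate (both C1 epimers) | CCC(=O)CC[C@]1(C)CCC(C(=O)OC)CC1=N[C@H](C)c1ccccc1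
F5 | step 13 | methyl 3β-angeloyloxy-4α,5α-epoxyeudesm-11(13)-en-12-oate | C=C(C(=O)OC)[C@@H]1CC[C@@]2(C)CC[C@H](OC(=O)/C(C)=C\C)[C@@]3(C)O[C@@]23C1
F6 | step 13 | methyl 3β-angeloyloxy-5α-hydroxyeudesma-4(15),11(13)-dien-12-oate | C=C(C(=O)OC)[C@@H]1CC[C@@]2(C)CC[C@H](OC(=O)/C(C)=C\C)C(=C)[C@]2(O)C1
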